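**Strategy**

Everything rests on disconnecting the two methyl groups of ring B, C8–C17 and C9–C20. In ring B the methyl-bearing carbons C8 and C9 are neighbours, C9 is quaternary and also carries the C11–C15 chain, and the adjacent C10 can be a ketone before ring A is annulated. One operation, a copper-catalysed enantioselective transfer of methyl from Me3Al to C8 of a 2-alkylcyclohexenone followed by methylation of the resulting C9–C10 enolate, sets both stereocentres with the methyls trans. The precursor is cyclohex-2-enone carrying the (R)-3-methylpentyl chain at C9, its C15 end held as a triisopropylsilyl ether so that no ester is exposed to the enolate or to methyllithium.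

Key step: step 7

Remark: halimane numbering is used throughout (ring A = C1–C5 and C10; ring B = C5–C10; C17 on C8, C20 on C9, chain C11–C15 with C16 on C13). The ligand L* is a biphenol-derived N,N-bis(1-arylethyl)phosphoramidite; its enantiomer is assumed to be the one that delivers methyl to the Re face of C8, to be fixed on 2-methylcyclohex-2-enone as a model.

**Route**

Step 1
Reactants: 1 methyl hydrogen (R)-3-methylglutarate
Product: 2 methyl (3R)-5-hydroxy-3-methylpentanoate
Conditions: BH3·SMe2 (1.1 equiv), THF, −10 °C → rt; MeOH quench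
Reagents that add atoms: none
Why: Chemoselective borane reduction of the carboxylic acid (through its acyloxyborane) in the presence of the methyl ester leaves the C13 centre untouched, and the crude hydroxy ester is carried on at once so that it has no time to lactonise.

Step 2
Reactants: 2 methyl (3R)-5-hydroxy-3-methylpentanoate
Product: 3 methyl (3S)-5-iodo-3-methylpentanoate
Conditions: I2, PPh3, imidazole, CH2Cl2, 0 °C → rt
Reagents that add atoms: iodine, [I][I]
Why: Appel-type iodination in which iodide displaces the alkoxyphosphonium ion of the primary alcohol by SN2, remote from C13, whose spatial arrangement is unchanged (the descriptor becomes S only through the change in priorities).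

Step 3
Reactants: 3 methyl (3S)-5-iodo-3-methylpentanoate
Product: 4 (3S)-5-iodo-3-methylpentan-1-ol
Conditions: i-Bu2AlH (2.2 equiv), CH2Cl2, −78 → 0 °C; aq. Rochelle salt
Reagents that add atoms: none
Why: Hydride reduction of the ester to the primary alcohol with i-Bu2AlH, which does not reduce a primary alkyl iodide at this temperature, followed by a neutral tartrate work-up that avoids base-induced closure to the tetrahydropyran.

Step 4
Reactants: 4 (3S)-5-iodo-3-methylpentan-1-ol
Product: 5 {[(3S)-5-iodo-3-methylpentyl]oxy}tri(propan-2-yl)silane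
Conditions: i-Pr3SiCl, imidazole, DMF, 0 °C → rt
Reagents that add atoms: chlorotri(propan-2-yl)silane, CC(C)[Si](Cl)(C(C)C)C(C)C
Why: Standard silylation of a primary alcohol, the triisopropylsilyl ether being chosen because it withstands organozinc, Me3Al, MeLi, TiCl4, KOH in methanol, BF3·OEt2 and Raney Ni, none of which an ester at C15 would survive cleanly.

Step 5
Reactants: 6 cyclohex-2-en-1-one
Product: 7 2-iodocyclohex-2-en-1-one
Conditions: I2, K2CO3, DMAP (cat.), THF/H2O (1:1), rt
Reagents that add atoms: iodine, [I][I]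
Why: α-Iodination of an enone by a Baylis–Hillman-type sequence, in which the amine adds in conjugate fashion, the enolate is iodinated and the amine is eliminated again.

Step 6
Reactants: 5 {[(3S)-5-iodo-3-methylpentyl]oxy}tri(propan-2-yl)silane; 7 2-iodocyclohex-2-en-1-one
Product: 9 2-[(3R)-3-methyl-5-{[tri(propan-2-yl)silyl]oxy}pentyl]cyclohex-2-en-1-one, via alkylzinc iodide 8 (not isolated)
Conditions: Zn dust (activated with BrCH2CH2Br, Me3SiCl), LiCl, THF, 40 °C; then 7, Pd2(dba)3 (2.5 mol %), P(2-furyl)3 (10 mol %), THF/DMF, rt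
Reagents that add atoms: none
Why: Negishi coupling in which zinc inserts into the primary C–I bond and the alkylzinc iodide transmetalates to the palladium complex formed by oxidative addition of the α-iodoenone, reductive elimination forming C9–C11 while the silyl ether, the enone and the C13 centre are untouched.

Step 7
Reactants: 9 2-[(3R)-3-methyl-5-{[tri(propan-2-yl)silyl]oxy}pentyl]cyclohex-2-en-1-one
Product: 12 (2R,3R)-2,3-dimethyl-2-[(3R)-3-methyl-5-{[tri(propan-2-yl)silyl]oxy}pentyl]cyclohexan-1-one, via dimethylaluminium enolate 10 (not isolated), via lithium trimethylaluminate enolate 11 (not isolated)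
Conditions: Me3Al (1.5 equiv), copper thiophene-2-carboxylate (CuTC, C5H3CuO2S, 5 mol %), phosphoramidite L* (10 mol %), Et2O, −30 °C; then MeLi (1.5 equiv), THF, −30 °C; HMPA, MeI (5 equiv), −30 °C → rt
Reagents that add atoms: trimethylaluminium, C[Al](C)C; iodomethane, CI
Why: The monovalent copper–phosphoramidite complex takes a methyl group from Me3Al, binds the enone as a π-complex and, through a trivalent copper σ-alkyl intermediate, reductively eliminates to place methyl on the Re face of C8, leaving the regiodefined C9–C10 dimethylaluminium enolate 10. This is the known copper-catalysed asymmetric conjugate addition of trialkylaluminium reagents to 2-substituted cyclohexenones with alkylation of the enolate, and no ring is closed. C8 is controlled by the ligand, the remote C13 centre being a bystander. MeLi converts 10 into the more nucleophilic aluminate 11, which MeI methylates at carbon in THF/HMPA, and C9 is controlled by the substrate: the C8 methyl sits pseudoaxial in the enolate to avoid allylic strain with the C9 chain, so MeI enters axially on the opposite face, giving C17 and C20 trans and the chain cis to C17. The step needs enantiofacial selectivity at C8 (from the ligand), a single enolate regioisomer (from the conjugate addition itself) and methylation at C9 instead of at oxygen or C5 (soft MeI on the ate complex at low temperature, with a silyl ether that, unlike an ester, is inert to MeLi and to the enolate).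

Step 8
Reactants: 12 (2R,3R)-2,3-dimethyl-2-[(3R)-3-methyl-5-{[tri(propan-2-yl)silyl]oxy}pentyl]cyclohexan-1-one
Product: 13 trimethyl({(5R,6R)-5,6-dimethyl-6-[(3R)-3-methyl-5-{[tri(propan-2-yl)silyl]oxy}pentyl]cyclohex-1-en-1-yl}oxy)silane
Conditions: Me3SiOTf, Et3N, CH2Cl2, 0 °C → rt
Reagents that add atoms: trimethylsilyl trifluoromethanesulfonate, C[Si](C)(C)OS(=O)(=O)C(F)(F)F
Why: Soft enolisation and O-silylation of the ketone, which can give only the C5–C10 enol ether because C9 is quaternary, so neither C8 nor C9 is at risk.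

Step 9
Reactants: 13 trimethyl({(5R,6R)-5,6-dimethyl-6-[(3R)-3-methyl-5-{[tri(propan-2-yl)silyl]oxy}pentyl]cyclohex-1-en-1-yl}oxy)silane; 14 mesityl oxide (4-methylpent-3-en-2-one)
Product: 15 (2R,3R,6S)-2,3-dimethyl-2-[(3R)-3-methyl-5-{[tri(propan-2-yl)silyl]oxy}pentyl]-6-(2-methyl-4-oxopentan-2-yl)cyclohexan-1-one
Conditions: TiCl4 (1.1 equiv), CH2Cl2, −78 °C; aq. NaHCO3
Reagents that add atoms: none
Why: Mukaiyama–Michael addition in which C5 of the enol silane attacks the β-carbon of TiCl4-activated mesityl oxide to form C4–C5 with the quaternary C4, and the new C5 centre should arise by attack on the face opposite the pseudoaxial C9 chain in the half-chair that keeps the C8 methyl equatorial, which puts the new substituent trans to the chain and cis to C20 (the centre stays epimerisable and is settled in step 10).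

Step 10
Reactants: 15 (2R,3R,6S)-2,3-dimethyl-2-[(3R)-3-methyl-5-{[tri(propan-2-yl)silyl]oxy}pentyl]-6-(2-methyl-4-oxopentan-2-yl)cyclohexan-1-one
Product: 17 (4aS,7R,8R)-4,4,7,8-tetramethyl-8-[(3R)-3-methyl-5-{[tri(propan-2-yl)silyl]oxy}pentyl]-4,4a,5,6,7,8-hexahydronaphthalen-2(3H)-one, via ketol 16 (not isolated)
Conditions: KOH, MeOH, 60 °C
Reagents that add atoms: none
Why: Intramolecular aldol condensation (the closing stage of a Robinson annulation) in which the methyl ketone enolate C1 adds to the C10 carbonyl in a 6-(enolexo)-exo-trig closure helped by the C4 gem-dimethyl group and E1cB loss of water from ketol 16 gives the conjugated C1=C10 enone, while C5, which can equilibrate through the ring B enolate and the extended dienolate, should settle as the epimer formed in step 9 because only that epimer lets ring B keep C4, C17 and C20 equatorial with the chain alone axial, whereas its C5 epimer would need both methyls axial.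

Step 11
Reactants: 17 (4aS,7R,8R)-4,4,7,8-tetramethyl-8-[(3R)-3-methyl-5-{[tri(propan-2-yl)silyl]oxy}pentyl]-4,4a,5,6,7,8-hexahydronaphthalen-2(3H)-one
Product: 18 the 1,3-dithiolane (ethylene dithioketal) of 17 at C2, with C1=C10 and all stereocentres as in 17
Conditions: HSCH2CH2SH, BF3·OEt2, CH2Cl2, 0 °C → rt
Reagents that add atoms: ethane-1,2-dithiol, SCCS
Why: Lewis-acid-catalysed dithioketalisation of the enone carbonyl, in which conjugate addition of thiol is blocked by the fully substituted β-carbon C10 and the double bond is expected to stay at C1=C10 as it does in the dithioketals of steroidal 4-en-3-ones.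

Step 12
Reactants: 18 the 1,3-dithiolane of 17
Product: 19 {[(3R)-3-methyl-5-[(1R,2R,4aS)-1,2,5,5-tetramethyl-1,2,3,4,4a,5,6,7-octahydronaphthalen-1-yl]pentyl]oxy}tri(propan-2-yl)silane
Conditions: Raney Ni (W-2, deactivated by reflux in acetone), EtOH, rt → 60 °C
Reagents that add atoms: none
Why: Mozingo reduction in which hydrogen-laden nickel cleaves both C–S bonds to leave C2 as a methylene group, a deactivated catalyst at moderate temperature being expected to spare the hindered trisubstituted C1=C10 bond and the silyl ether.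

Step 13
Reactants: 19 {[(3R)-3-methyl-5-[(1R,2R,4aS)-1,2,5,5-tetramethyl-1,2,3,4,4a,5,6,7-octahydronaphthalen-1-yl]pentyl]oxy}tri(propan-2-yl)silane
Product: 20 (3R)-3-methyl-5-[(1R,2R,4aS)-1,2,5,5-tetramethyl-1,2,3,4,4a,5,6,7-octahydronaphthalen-1-yl]pentan-1-ol
Conditions: Bu4NF, THF, rt
Reagents that add atoms: none
Why: Fluoride-induced cleavage of the Si–O bond, driven by the strength of the Si–F bond, frees the C15 alcohol without touching the alkene or any stereocentre.

Step 14
Reactants: 20 (3R)-3-methyl-5-[(1R,2R,4aS)-1,2,5,5-tetramethyl-1,2,3,4,4a,5,6,7-octahydronaphthalen-1-yl]pentan-1-ol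
Product: 21 (3R)-3-methyl-5-[(1R,2R,4aS)-1,2,5,5-tetramethyl-1,2,3,4,4a,5,6,7-octahydronaphthalen-1-yl]pentanoic acid
Conditions: TEMPO (20 mol %), PhI(OAc)2 (2.5 equiv), MeCN/H2O (1:1), rt
Reagents that add atoms: water, O
Why: Oxoammonium (TEMPO) oxidation in aqueous acetonitrile takes the primary alcohol to the aldehyde and its hydrate on to the acid, leaving the trisubstituted alkene alone and C13 safe because it is β and not α to the new carbonyl.

Step 15
Reactants: 21 (3R)-3-methyl-5-[(1R,2R,4aS)-1,2,5,5-tetramethyl-1,2,3,4,4a,5,6,7-octahydronaphthalen-1-yl]pentanoic acid; 22 (R)-solketal [(4R)-2,2-dimethyl-1,3-dioxolan-4-yl]methanol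
Product: 23 [(4S)-2,2-dimethyl-1,3-dioxolan-4-yl]methyl (3R)-3-methyl-5-[(1R,2R,4aS)-1,2,5,5-tetramethyl-1,2,3,4,4a,5,6,7-octahydronaphthalen-1-yl]pentanoate
Conditions: DCC, DMAP (cat.), CH2Cl2, 0 °C → rt
Reagents that add atoms: none
Why: Steglich esterification through the O-acylisourea and acylpyridinium ion acylates the primary alcohol of 22, whose stereocentre supplies the glycerol C2 configuration unchanged in space (the descriptor becomes S only through the change in priorities).

Step 16
Reactants: 23 [(4S)-2,2-dimethyl-1,3-dioxolan-4-yl]methyl ester of acid 21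
Product: 24 (2S)-2,3-dihydroxypropyl (3R)-3-methyl-5-[(1R,2R,4aS)-1,2,5,5-tetramethyl-1,2,3,4,4a,5,6,7-octahydronaphthalen-1-yl]pentanoate
Conditions: AcOH/H2O (4:1), 45 °C
Reagents that add atoms: none
Why: Mild acid hydrolysis of the terminal acetonide frees the 1,2-diol under conditions gentle enough to keep the ester, the trisubstituted alkene and the glycerol stereocentre intact and to limit acyl migration.

Step 17
Reactants: 24 (2S)-2,3-dihydroxypropyl ester of acid 21
Product: 25 (2S)-3-acetoxy-2-hydroxypropyl (3R)-3-methyl-5-[(1R,2R,4aS)-1,2,5,5-tetramethyl-1,2,3,4,4a,5,6,7-octahydronaphthalen-1-yl]pentanoate (CNP0317518.1)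
Conditions: AcCl (1.05 equiv), 2,4,6-collidine, CH2Cl2, −78 °C
Reagents that add atoms: acetyl chloride, CC(=O)Cl
Why: Selective acylation of the primary over the secondary hydroxyl with an acid chloride and a hindered weak base at low temperature relies on steric differentiation, leaves the secondary alcohol free and creates no new stereocentre.

**Compound list**

1 | methyl hydrogen (R)-3-methylglutarate | COC(=O)C[C@H](C)CC(=O)O | starting material
2 | methyl (3R)-5-hydroxy-3-methylpentanoate | COC(=O)C[C@H](C)CCO | intermediate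
3 | methyl (3S)-5-iodo-3-methylpentanoate | COC(=O)C[C@H](C)CCI | intermediate
4 | (3S)-5-iodo-3-methylpentan-1-ol | OCC[C@H](C)CCI | intermediate
5 | {[(3S)-5-iodo-3-methylpentyl]oxy}tri(propan-2-yl)silane | CC(C)[Si](C(C)C)(C(C)C)OCC[C@H](C)CCI | intermediate
6 | cyclohex-2-en-1-one | O=C1C=CCCC1 | starting material
7 | 2-iodocyclohex-2-en-1-one | O=C1C(I)=CCCC1 | intermediate
8 | [(3S)-3-methyl-5-{[tri(propan-2-yl)silyl]oxy}pentyl]zinc iodide (not isolated) | CC(C)[Si](C(C)C)(C(C)C)OCC[C@H](C)CC[Zn]I | intermediate
9 | 2-[(3R)-3-methyl-5-{[tri(propan-2-yl)silyl]oxy}pentyl]cyclohex-2-en-1-one | CC(C)[Si](C(C)C)(C(C)C)OCC[C@H](C)CCC1=CCCCC1=O | intermediate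
10 | dimethylaluminium (3R)-3-methyl-2-[(3R)-3-methyl-5-{[tri(propan-2-yl)silyl]oxy}pentyl]cyclohex-1-en-1-olate (not isolated) | CC(C)[Si](C(C)C)(C(C)C)OCC[C@H](C)CCC1=C(O[Al](C)C)CCC[C@H]1C | intermediate
11 | lithium trimethyl{(3R)-3-methyl-2-[(3R)-3-methyl-5-{[tri(propan-2-yl)silyl]oxy}pentyl]cyclohex-1-en-1-olato}aluminate (not isolated) | CC(C)[Si](C(C)C)(C(C)C)OCC[C@H](C)CCC1=C(O[Al-](C)(C)C)CCC[C@H]1C.[Li+] | intermediate
12 | (2R,3R)-2,3-dimethyl-2-[(3R)-3-methyl-5-{[tri(propan-2-yl)silyl]oxy}pentyl]cyclohexan-1-one | CC(C)[Si](C(C)C)(C(C)C)OCC[C@H](C)CC[C@@]1(C)C(=O)CCC[C@H]1C | intermediate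
13 | trimethyl({(5R,6R)-5,6-dimethyl-6-[(3R)-3-methyl-5-{[tri(propan-2-yl)silyl]oxy}pentyl]cyclohex-1-en-1-yl}oxy)silane | CC(C)[Si](C(C)C)(C(C)C)OCC[C@H](C)CC[C@@]1(C)C(O[Si](C)(C)C)=CCC[C@H]1C | intermediate
14 | mesityl oxide (4-methylpent-3-en-2-one) | CC(C)=CC(C)=O | starting material
15 | (2R,3R,6S)-2,3-dimethyl-2-[(3R)-3-methyl-5-{[tri(propan-2-yl)silyl]oxy}pentyl]-6-(2-methyl-4-oxopentan-2-yl)cyclohexan-1-one | CC(C)[Si](C(C)C)(C(C)C)OCC[C@H](C)CC[C@@]1(C)C(=O)[C@H](C(C)(C)CC(C)=O)CC[C@H]1C | intermediate
16 | C10 ketol: (4aS,7R,8R)-8a-hydroxy-4,4,7,8-tetramethyl-8-[(3R)-3-methyl-5-{[tri(propan-2-yl)silyl]oxy}pentyl]octahydronaphthalen-2(1H)-one, carbinol configuration at C10 left open since both epimers dehydrate (not isolated) | CC(C)[Si](C(C)C)(C(C)C)OCC[C@H](C)CC[C@@]1(C)C2(O)CC(=O)CC(C)(C)[C@@H]2CC[C@H]1C | intermediate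
17 | (4aS,7R,8R)-4,4,7,8-tetramethyl-8-[(3R)-3-methyl-5-{[tri(propan-2-yl)silyl]oxy}pentyl]-4,4a,5,6,7,8-hexahydronaphthalen-2(3H)-one | CC(C)[Si](C(C)C)(C(C)C)OCC[C@H](C)CC[C@@]1(C)C2=CC(=O)CC(C)(C)[C@@H]2CC[C@H]1C | intermediate
18 | 1,3-dithiolane of 17 at C2 | CC(C)[Si](C(C)C)(C(C)C)OCC[C@H](C)CC[C@@]1(C)C2=CC3(SCCS3)CC(C)(C)[C@@H]2CC[C@H]1C | intermediate
19 | {[(3R)-3-methyl-5-[(1R,2R,4aS)-1,2,5,5-tetramethyl-1,2,3,4,4a,5,6,7-octahydronaphthalen-1-yl]pentyl]oxy}tri(propan-2-yl)silane | CC(C)[Si](C(C)C)(C(C)C)OCC[C@H](C)CC[C@@]1(C)C2=CCCC(C)(C)[C@@H]2CC[C@H]1C | intermediate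
20 | (3R)-3-methyl-5-[(1R,2R,4aS)-1,2,5,5-tetramethyl-1,2,3,4,4a,5,6,7-octahydronaphthalen-1-yl]pentan-1-ol | OCC[C@H](C)CC[C@@]1(C)C2=CCCC(C)(C)[C@@H]2CC[C@H]1C | intermediate
21 | (3R)-3-methyl-5-[(1R,2R,4aS)-1,2,5,5-tetramethyl-1,2,3,4,4a,5,6,7-octahydronaphthalen-1-yl]pentanoic acid | OC(=O)C[C@H](C)CC[C@@]1(C)C2=CCCC(C)(C)[C@@H]2CC[C@H]1C | intermediate
22 | (R)-solketal, [(4R)-2,2-dimethyl-1,3-dioxolan-4-yl]methanol | OC[C@@H]1COC(C)(C)O1 | starting material
23 | [(4S)-2,2-dimethyl-1,3-dioxolan-4-yl]methyl ester of 21 | O=C(OC[C@@H]1COC(C)(C)O1)C[C@H](C)CC[C@@]2(C)C3=CCCC(C)(C)[C@@H]3CC[C@H]2C | intermediate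
24 | (2S)-2,3-dihydroxypropyl ester of 21 | O=C(OC[C@@H](O)CO)C[C@H](C)CC[C@@]1(C)C2=CCCC(C)(C)[C@@H]2CC[C@H]1C | intermediate
25 | (2S)-3-acetoxy-2-hydroxypropyl (3R)-3-methyl-5-[(1R,2R,4aS)-1,2,5,5-tetramethyl-1,2,3,4,4a,5,6,7-octahydronaphthalen-1-yl]pentanoate | CC(=O)OC[C@H](O)COC(=O)C[C@H](C)CC[C@@]1(C)C2=CCCC(C)(C)[C@@H]2CC[C@H]1C | target

**Step count**

Total: 17 steps. Longest linear sequence: 16 steps (steps 1–4 and 6–17); step 5 is a one-step side branch.

**Steps most likely to fail**

Step 7. Methyl transfer to the β-carbon of an enone whose 2-substituent is larger than methyl may be slow or lose enantiofacial control. The aluminate enolate may also be quenched by proton transfer, or methylated at oxygen or (after enolate equilibration) at C5, before C9 is methylated. The fallback sets out from 9 and separates the two bond formations. The conjugate addition is run as above to enolate 10, which is silylated with Me3SiOTf to the trimethylsilyl enol ether F1; this is isolated, and its enantiomeric purity can be checked. MeLi in THF at 0 °C then cleaves the O–Si bond to give the regiodefined lithium enolate F2, which is methylated with MeI in THF/DMPU anti to the C8 methyl. The fallback rejoins the route at 12. A minor enantiomeric series at C8/C9 would appear as a C13 diastereomer and could be removed at 12 or at acid 21.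

Step 10. Under equilibrating base the Michael addition may reverse (loss of mesityl oxide) faster than the enolate attacks the hindered C10 carbonyl, and C5 may equilibrate to a less favourable ratio than expected. The fallback sets out from 15 and never enolises C5. Kinetic deprotonation of the methyl ketone with LDA in the presence of Me3SiCl (THF, −78 °C) gives the terminal enol silane F3. TiCl4 in CH2Cl2 at −78 °C then effects an intramolecular Mukaiyama aldol addition to C10 to give ketol 16, which is dehydrated with catalytic TsOH in toluene at 40 °C. The fallback rejoins the route at 17 with the C5 configuration from step 9.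

Step 12. On the nickel surface the allylic C–S cleavage may be accompanied by migration of the double bond away from C1=C10 or by its saturation, and desulfurisation may stop halfway. The fallback sets out from 17 and removes the C2 oxygen without sulfur. Luche reduction (NaBH4, CeCl3·7H2O, MeOH, 0 °C) gives the allylic alcohol F4, and acetylation (Ac2O, pyridine, DMAP) gives the allylic acetate F5. Reduction with LiBHEt3 and catalytic Pd(PPh3)4 in THF proceeds through the π-allyl complex of divalent palladium, which takes hydride at its less hindered terminus C2, so the double bond stays at C1=C10. The fallback rejoins the route at 19.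

**Further compounds**

F1 | step 7 | trimethyl({(3R)-3-methyl-2-[(3R)-3-methyl-5-{[tri(propan-2-yl)silyl]oxy}pentyl]cyclohex-1-en-1-yl}oxy)silane | CC(C)[Si](C(C)C)(C(C)C)OCC[C@H](C)CCC1=C(O[Si](C)(C)C)CCC[C@H]1C
F2 | step 7 | lithium (3R)-3-methyl-2-[(3R)-3-methyl-5-{[tri(propan-2-yl)silyl]oxy}pentyl]cyclohex-1-en-1-olate | CC(C)[Si](C(C)C)(C(C)C)OCC[C@H](C)CCC1=C(O[Li])CCC[C@H]1C
F3 | step 10 | (2R,3R,6S)-2,3-dimethyl-2-[(3R)-3-methyl-5-{[tri(propan-2-yl)silyl]oxy}pentyl]-6-{2-methyl-4-[(trimethylsilyl)oxy]pent-4-en-2-yl}cyclohexan-1-one | CC(C)[Si](C(C)C)(C(C)C)OCC[C@H](C)CC[C@@]1(C)C(=O)[C@H](C(C)(C)CC(=C)O[Si](C)(C)C)CC[C@H]1C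
F4 | step 12 | (4aS,7R,8R)-4,4,7,8-tetramethyl-8-[(3R)-3-methyl-5-{[tri(propan-2-yl)silyl]oxy}pentyl]-2,3,4,4a,5,6,7,8-octahydronaphthalen-2-ol (both C2 epimers) | CC(C)[Si](C(C)C)(C(C)C)OCC[C@H](C)CC[C@@]1(C)C2=CC(O)CC(C)(C)[C@@H]2CC[C@H]1C
F5 | step 12 | acetate of F4 (both C2 epimers) | CC(C)[Si](C(C)C)(C(C)C)OCC[C@H](C)CC[C@@]1(C)C2=CC(OC(C)=O)CC(C)(C)[C@@H]2CC[C@H]1C
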